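Readings and results come from a simulation for an exercise; the scatter is artificial.

**The question.** Ask how much substrate has reacted after 20 min in Thursday's and Friday's flasks, and whether raising [scavenger] moves that part.

| flask | substrate | reagent | scavenger | initiator | remark | time |
|---|---|---|---|---|---|---|
| south-east | 0.050 M | 0.075 M | 0.041 M | 0.65 mM | run made earlier |  |
| north-east | 0.050 M | 0.075 M | 0.048 M | 0.65 mM | run made earlier |  |
| Thursday's | 0.050 M | 0.0750 M | 0.0500 M | 0.65 mM |  | 20 min |
| Friday's | 0.050 M | 0.0750 M | 0.0750 M | 0.65 mM |  | 20 min |

- south-east (time / min: substrate / %, target / %): 0.833: 39.4, 33.0; 1.33: 28.3, 42.3; 2.00: 20.0, 50.0; 3.00: 28.2, 52.7; 4.00: 33.0, 53.0; 6.00: 38.7, 54.2; 10.0: 42.1, 53.4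
- north-east (time / min: substrate / %, target / %): 0.833: 40.7, 31.5; 1.33: 27.9, 42.2; 2.00: 23.0, 52.6; 3.00: 30.0, 54.6; 4.00: 36.0, 54.4; 6.00: 42.6, 54.6; 10.0: 44.2, 53.1

(scatter of a reading: 1 percentage point)

- a reading of substrate is of its free form alone

1. part of the substrate that has reacted at the end, Thursday's
2. part of the substrate that has reacted at the end, Friday's
3. what raising the concentration of scavenger from its lowest to its highest value here does to the part of the substrate that has reacted (changes below 5 percentage points count as none) (it falls / it rises / no change)

**The hold-up.** Subtract free substrate and target from the charge and call the remainder the hold-up: in the north-east run it reads 24.4 % at 2.00 min and 9.60 % at 4.00 min. Treat its fall as pseudo-first-order, which gives 0.466 min⁻¹ as the drain rate, the logarithmic fall of the hold-up per minute. The south-east run, with lower [scavenger], reads slower at 0.381 min⁻¹.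

**The estimate.** Count as reacted whatever is not free, so target plus hold-up. North-east target reads a plateau averaging 54.2 % from 3.00 min on, and Thursday's [scavenger] lies beside that run's, so carry the drain rate on to 20 min: this reckoning leaves a hold-up of 0.00551 % and puts Thursday's reacted part at 54.2 %.

**The weak link.** The drain rate predicts 0.585 % at 10.0 min, yet the north-east run reads 2.70 % there. Distrust the tail, then, and take that reading as a ceiling, which puts Thursday's between 54.2 % and 56.9 %. Assume the same plateau for Friday's, though no run reaches 0.0750 M; the window is 2.7 percentage points wide, against the 5 points that counts, so commit to no change.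

**The forecast.** It gives 55 %, 56 % and no change, holding that “By 20 min, reacted ≈ target plus a little loss”; its 55 % stands above my 54.2 %, inside the window.

**The result.** The flasks give 54.1 % and 54.3 %: no change, a change of 0.19 points.

    reagent + first chain carrier → target + second chain carrier (k = 3.06 × 10⁶ L mol⁻¹ s⁻¹)
    scavenger + released group → scavenged by-product (k = 5.70 L mol⁻¹ s⁻¹)
    initiator → 2 initiating radical (k = 9.90 × 10⁻⁵ s⁻¹)
    substrate + second chain carrier → released group + first chain carrier (k = 3.63 × 10⁵ L mol⁻¹ s⁻¹)
    substrate + released group ⇌ idle adduct, settled at all times (K = 1510 L mol⁻¹)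
    2 second chain carrier → ended chains (k = 8.50 × 10⁷ L mol⁻¹ s⁻¹)
    substrate + initiating radical → capped initiator + first chain carrier (k = 1.58 × 10⁷ L mol⁻¹ s⁻¹)
    2 reagent → self-condensation product (k = 0.379 L mol⁻¹ s⁻¹)

**The neighbour.** Part of the hold-up appears here as idle adduct, which in Thursday's flask falls from 2.02 % at 10.0 min to 0.205 % at 20.0 min, a drain of 0.229 min⁻¹, about half the rate read in the north-east run. Now read Thursday's flask at 5.0 min: carry the north-east hold-up and drain rate on from 4.00 min, add the north-east plateau, and get 60.2 %. Thursday's flask at that time gives 61.2 %, holding 53.6 % target and 7.53 % idle adduct.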